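The plan rests on cutting ring A (C1, C2, C3, C4, C5, C10; C4 carries carboxyl carbon C15, C5 the methyl group) back to a cycloheptanone in which the future C15 still lies in the ring between C5 and C4. An (S)-configured 6-7 Robinson annulation product is converted into an α-diazo ketone whose photochemical Wolff rearrangement shifts quaternary C5 to C4, expels the ring carbonyl carbon as the C15 carboxyl group and, by protonation anti to the C5 methyl group, sets C4. The step exploits the carboxyl-bearing C4 next to quaternary C5 of ring A; the ring B enone is masked as a dithiolane. C7 and C1 are functionalised afterwards under control of the C5 methyl group.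

Key step: step 5

Remark (numbering): bicyclic compounds 8 to 15 and 28 to 31 carry the numbering of the target: ring A = C1, C2, C3, C4, C5, C10; ring B = C5, C6, C7, C8, C9, C10; C8 is the ketone, C15 the carboxyl carbon on C4; β is the face of the C5 methyl group. Compounds 4 to 7 carry benzo[7]annulene numbering (C4a = future C5, C5 = future C15, C6 = future C4).

Remark (assumption): 2-methylcycloheptane-1,3-dione (1) is taken as a purchasable compound; it is otherwise one C-methylation away from cycloheptane-1,3-dione.

Step 1
Reactants: 1 2-methylcycloheptane-1,3-dione; 2 methyl vinyl ketone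
Product: 3 2-methyl-2-(3-oxobutyl)cycloheptane-1,3-dione
Conditions: Et3N (0.1 equiv), MeCN, rt to 40 °C
Reagents that add atoms: methyl vinyl ketone (2), CC(=O)C=C
Why: Amine-catalysed Michael addition of the doubly activated C2–H of the 1,3-dione to the enone should give the triketone; no stereocentre is formed.

Step 2
Reactants: 3 2-methyl-2-(3-oxobutyl)cycloheptane-1,3-dione
Product: 4 (4aS)-4a-methyl-4,4a,6,7,8,9-hexahydro-3H-benzo[7]annulene-2,5-dione
Conditions: phenylalanine (1 equiv, one enantiomer), (1S)-(+)-camphor-10-sulfonic acid (0.5 equiv), DMF, 30 to 70 °C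
Reagents that add atoms: none
Why: Amino-acid-mediated intramolecular aldol condensation (Hajos–Parrish–Eder–Sauer–Wiechert reaction, second stage of the Robinson annulation) runs through the enamine of the side-chain ketone, which distinguishes the two enantiotopic ring carbonyls; the phenylalanine enantiomer that furnishes the (S)-configured quaternary carbon is the one used, induction being expected by analogy with the amino-acid-mediated cyclisation of the cyclohexanedione homologue, and the enantiomeric purity is to be checked and raised by crystallisation if needed.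

Step 3
Reactants: 4 (4aS)-4a-methyl-4,4a,6,7,8,9-hexahydro-3H-benzo[7]annulene-2,5-dione
Product: 5 (4aS)-enone dithiolane: 4 with the C2 (enone) carbonyl as spiro-1,3-dithiolane, C1=C9a alkene and C5 ketone unchanged
Conditions: HSCH2CH2SH (1.05 equiv), BF3·OEt2 (0.2 equiv), AcOH, rt
Reagents that add atoms: ethane-1,2-dithiol, SCCS
Why: Acid-catalysed dithioketalisation should take the conjugated carbonyl selectively (through the stabilised allylic thionium ion, with the alkene staying in place) and leave the hindered cycloheptanone next to the quaternary carbon free, so that the enone is silent towards base and light in the next two steps.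

Step 4
Reactants: 5 (4aS)-enone dithiolane
Product: 7 (4aS)-6-diazo-5-ketone: 5 with C6 as C=N2, via sodium hydroxymethylene enolate 6 (not isolated)
Conditions: NaH, HCO2Et, THF, 0 °C to rt; then 4-acetamidobenzenesulfonyl azide, rt; aq. NaOH wash
Reagents that add atoms: 4-acetamidobenzenesulfonyl azide, CC(=O)Nc1ccc(cc1)S(=O)(=O)N=[N+]=[N-] (the N2 unit of 7); ethyl formate, CCOC=O, together with NaH, [Na+].[H-] (formyl carbon and sodium of intermediate 6 only)
Why: Claisen formylation at the only enolisable position (the CH2 next to the ring ketone) followed by Regitz deformylative diazo transfer should give the α-diazo ketone without touching the stereocentre.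

Step 5
Reactants: 7 (4aS)-6-diazo-5-ketone
Product: 9 2-(trimethylsilyl)ethyl (4S,5R)-ester: ring A six-membered with CO2CH2CH2SiMe3 at C4 on the β face (cis to the C5 methyl), C9=C10 alkene and C8 spiro-1,3-dithiolane, via ketene 8 (not isolated)
Conditions: hν (365 nm, or medium-pressure Hg lamp through Pyrex), Me3SiCH2CH2OH (5 equiv), THF, 0 to 20 °C
Reagents that add atoms: 2-(trimethylsilyl)ethanol, C[Si](C)(C)CCO
Why: Irradiation of the cyclic, s-cis-locked α-diazo ketone expels N2 with 1,2-shift of C5 from the carbonyl carbon to the diazo carbon (photochemical Wolff rearrangement), giving ketene 8 in which ring A has contracted from seven to six members and the former ring carbonyl carbon has become exocyclic C15; the alcohol then adds to the ketene and the resulting ester enol is protonated at C4. The closest known reaction type is the Wolff ring contraction of 2-diazocycloalkanones, including the D-ring contraction of steroidal 16-diazo-17-ketones, where a quaternary carbon bearing an angular methyl group migrates. No ring is closed by a cyclisation: ring A arises by the suprafacial 1,2-shift, which runs with retention at the migrating C5, so the quaternary stereocentre is carried over unchanged. The new stereocentre C4 is set in the protonation of the exocyclic enol, which should occur axially from the α face, anti to the axial C5 methyl group that hinders the equatorial β trajectory, while the α face lacks one syn-axial hydrogen because C10 is sp2; this places the ester β, cis to the methyl group. Regioselectivity needs no control because C5 is the only group that can migrate, and chemoselectivity is secured by the dithiolane, which removes the enone chromophore and the second carbonyl group.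

Step 6
Reactants: 9 2-(trimethylsilyl)ethyl (4S,5R)-ester with C8 dithiolane
Product: 10 2-(trimethylsilyl)ethyl (1S,8aR)-8a-methyl-6-oxo-1,2,3,4,6,7,8,8a-octahydronaphthalene-1-carboxylate (enone ester; target numbering 4S,5R, CO2R cis to the methyl)
Conditions: MeI (excess), CaCO3, MeCN/H2O (4:1), 50 °C
Reagents that add atoms: water, O
Why: S-Methylation turns sulfur into a leaving group and the allylic thionium ion is hydrolysed to the enone (alkylative dethioketalisation), leaving the ester and both stereocentres untouched.

Step 7
Reactants: 10 enone ester; 11 allyl bromide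
Product: 13 (4S,5R,7R)-7α-allyl enone ester: 10 with an allyl group at C7 trans to the C5 methyl, via lithium dienolate 12 (not isolated)
Conditions: LiN(i-Pr)2 (1.05 equiv), THF, −78 °C; then allyl bromide, DMPU, −78 to −30 °C
Reagents that add atoms: allyl bromide (11), C=CCBr; lithium diisopropylamide, [Li+].CC(C)[N-]C(C)C (lithium of intermediate 12 only)
Why: Kinetic deprotonation of the enone at the α' carbon C7 (the ester α-hydrogen at C4 is far less acidic) and alkylation of the cross-conjugated dienolate anti to the axial C5 methyl group should give the equatorial 7α-allyl compound, which is also the more stable epimer.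

Step 8
Reactants: 13 7α-allyl enone ester
Product: 14 (4S,5R,7R)-tert-butyldimethylsilyl dienol ether: C8(OSiMe2t-Bu)=C9 and C10=C1, other groups as in 13
Conditions: t-BuMe2SiOTf, Et3N, CH2Cl2, 0 °C to rt; non-aqueous work-up (pentane, filtration), used crude
Reagents that add atoms: tert-butyldimethylsilyl triflate, CC(C)(C)[Si](C)(C)OS(=O)(=O)C(F)(F)F
Why: O-Silylation of the enone and γ-deprotonation at C1 under equilibrating amine conditions should give the linearly conjugated heteroannular dienol ether, the tetrasubstituted cross-conjugated isomer through C7 being disfavoured.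

Step 9
Reactants: 14 silyl dienol ether
Product: 15 (1R,4S,5R,7R)-1β-hydroxy enone: 13 with an axial hydroxyl at C1 cis to the C5 methyl
Conditions: mCPBA (1.05 equiv), hexane/CH2Cl2, −20 °C; then THF/H2O, rt
Reagents that add atoms: 3-chloroperbenzoic acid, OOC(=O)c1cccc(Cl)c1
Why: Vinylogous Rubottom oxidation, in which the peracid attacks the electron-rich terminus C1 of the 1-silyloxy diene and the enone is regenerated on loss of silicon; axial β attack leading directly to a chair ring A, as in the 6β-hydroxylation of steroidal 3,5-dienol ethers, should place the hydroxyl cis to the C5 methyl group, and the monosubstituted allyl alkene is far less nucleophilic than the dienol ether.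

Step 10
Reactants: 16 (S)-4-benzyloxazolidin-2-one; 17 hexanoyl chloride
Product: 19 (S)-4-benzyl-3-hexanoyloxazolidin-2-one, via lithiated oxazolidinone 18 (not isolated)
Conditions: n-BuLi, THF, −78 °C; then hexanoyl chloride, −78 to 0 °C
Reagents that add atoms: hexanoyl chloride (17), CCCCCC(Cl)=O; n-butyllithium, [Li]CCCC (lithium of intermediate 18 only)
Why: N-Acylation of the lithiated oxazolidinone with the acid chloride, the auxiliary stereocentre being untouched.

Step 11
Reactants: 19 (S)-4-benzyl-3-hexanoyloxazolidin-2-one
Product: 21 (S)-4-benzyl-3-[(S)-2-methylhexanoyl]oxazolidin-2-one, via sodium enolate 20 (not isolated)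
Conditions: NaN(SiMe3)2, THF, −78 °C; then MeI, −78 °C
Reagents that add atoms: iodomethane, CI; NaN(SiMe3)2, [Na+].C[Si](C)(C)[N-][Si](C)(C)C (sodium of intermediate 20 only)
Why: Evans alkylation, in which the chelated (Z)-sodium enolate is methylated on the face opposite the benzyl group, which should set the (S)-configured methyl-bearing carbon.

Step 12
Reactants: 21 (S)-4-benzyl-3-[(S)-2-methylhexanoyl]oxazolidin-2-one
Product: 22 (S)-2-methylhexan-1-ol
Conditions: LiBH4, THF, MeOH (1 equiv), 0 °C
Reagents that add atoms: none
Why: Reductive removal of the auxiliary gives the primary alcohol without touching the α-stereocentre and returns the oxazolidinone.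

Step 13
Reactants: 22 (S)-2-methylhexan-1-ol; 23 ethyl 2-(triphenyl-λ5-phosphanylidene)propanoate
Product: 25 ethyl (S,E)-2,4-dimethyloct-2-enoate, via aldehyde 24 (not isolated)
Conditions: Dess–Martin periodinane, CH2Cl2, 0 °C to rt; then Ph3P=C(Me)CO2Et, rt
Reagents that add atoms: ethyl 2-(triphenyl-λ5-phosphanylidene)propanoate (23), CCOC(=O)C(C)=P(c1ccccc1)(c1ccccc1)c1ccccc1
Why: Dess–Martin oxidation gives the configurationally labile α-branched aldehyde, which is trapped in the same flask by the stabilised ylide in a Wittig reaction that should give the (E)-trisubstituted enoate.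

Step 14
Reactants: 25 ethyl (S,E)-2,4-dimethyloct-2-enoate
Product: 26 (S,E)-2,4-dimethyloct-2-enoic acid
Conditions: LiOH, THF/MeOH/H2O, rt; then dil. HCl
Reagents that add atoms: lithium hydroxide, [Li+].[OH-]
Why: Saponification of the ethyl ester under conditions in which the allylic γ-stereocentre is not acidic enough to epimerise.

Step 15
Reactants: 15 1β-hydroxy enone; 26 (S,E)-2,4-dimethyloct-2-enoic acid
Product: 28 (1R,4S,5R,7R)-diester: 15 with the C1 hydroxyl acylated by the (S,E)-2,4-dimethyloct-2-enoyl group, via mixed anhydride 27 (not isolated)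
Conditions: 2,4,6-Cl3C6H2COCl, Et3N, THF, rt; then 15, DMAP, toluene, rt to 40 °C
Reagents that add atoms: (S,E)-2,4-dimethyloct-2-enoic acid (26), OC(=O)/C(C)=C/[C@@H](C)CCCC; 2,4,6-trichlorobenzoyl chloride, O=C(Cl)c1c(Cl)cc(Cl)cc1Cl (aroyl group of intermediate 27 only)
Why: Yamaguchi esterification, in which DMAP attacks the less hindered enoyl carbonyl of the mixed anhydride and the acylpyridinium acylates the hindered axial C1 hydroxyl with retention at C1.

Step 16
Reactants: 28 diester
Product: 29 (1R,4S,5R,7R)-carboxylic acid: 28 with the C4 ester cleaved to CO2H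
Conditions: Bu4NF, THF, 0 °C to rt; dil. aq. HCl work-up
Reagents that add atoms: none
Why: Fluoride attacks silicon and the 2-silylethyl ester fragments to ethene, Me3SiF and the carboxylate (β-elimination), which leaves the C1 enoate ester intact.

Step 17
Reactants: 29 carboxylic acid
Product: 30 (1R,4S,5R,7S)-keto aldehyde: 29 with the C7 allyl group cut to CH2CHO
Conditions: OsO4 (2 mol %), NaIO4, 2,6-lutidine, dioxane/H2O (3:1), rt
Reagents that add atoms: sodium periodate, [Na+].[O-]I(=O)(=O)=O (terminal oxidant; the oxygen is relayed by catalytic OsO4, O=[Os](=O)(=O)=O)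
Why: Lemieux–Johnson oxidation, in which OsO4 dihydroxylates the monosubstituted alkene in preference to the two conjugated, electron-poor trisubstituted alkenes and NaIO4 cleaves the diol to the aldehyde.

Step 18
Reactants: 30 keto aldehyde
Product: 31 integric acid, (1R,4S,5R,7S) with (2E,4S)-2,4-dimethyloct-2-enoyl ester
Conditions: aq. CH2O, pyrrolidine (10 mol %), EtCO2H (10 mol %), i-PrOH, 40 °C
Reagents that add atoms: formaldehyde, C=O
Why: Amine-catalysed α-methylenation of the aldehyde (Mannich condensation with formaldehyde through the enamine, then elimination of the amine) builds the 2-substituted acrolein under nearly neutral conditions that should neither epimerise C7 nor move the new alkene into conjugation.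

Compound list

1 | 2-methylcycloheptane-1,3-dione | CC1C(=O)CCCCC1=O | starting material
2 | methyl vinyl ketone (but-3-en-2-one) | CC(=O)C=C | starting material
3 | 2-methyl-2-(3-oxobutyl)cycloheptane-1,3-dione | CC(=O)CCC1(C)C(=O)CCCCC1=O | intermediate
4 | (4aS)-4a-methyl-4,4a,6,7,8,9-hexahydro-3H-benzo[7]annulene-2,5-dione | O=C1CC[C@@]2(C)C(=C1)CCCCC2=O | intermediate
5 | (4aS)-enone dithiolane (C2 carbonyl of 4 as spiro-1,3-dithiolane, C5 ketone free) | S1CCSC12CC[C@@]3(C)C(=C2)CCCCC3=O | intermediate
6 | sodium enolate of the 6-(hydroxymethylene) derivative of 5 | S1CCSC12CC[C@@]3(C)C(=C2)CCCC(=C[O-])C3=O.[Na+] | intermediate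
7 | (4aS)-6-diazo-5-ketone derived from 5 | S1CCSC12CC[C@@]3(C)C(=C2)CCCC(=[N+]=[N-])C3=O | intermediate
8 | ring-contracted ketene (C4=C15=O exocyclic to six-membered ring A, C8 dithiolane) | S1CCSC12CC[C@@]3(C)C(=C2)CCCC3=C=O | intermediate
9 | 2-(trimethylsilyl)ethyl (4S,5R)-ester, CO2R cis to the C5 methyl, C8 dithiolane | S1CCSC12CC[C@@]3(C)C(=C2)CCC[C@@H]3C(=O)OCC[Si](C)(C)C | intermediate
10 | 2-(trimethylsilyl)ethyl (1S,8aR)-8a-methyl-6-oxo-1,2,3,4,6,7,8,8a-octahydronaphthalene-1-carboxylate | O=C1CC[C@@]2(C)C(=C1)CCC[C@@H]2C(=O)OCC[Si](C)(C)C | intermediate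
11 | allyl bromide (3-bromoprop-1-ene) | C=CCBr | starting material
12 | lithium dienolate of 10 (C7=C8–OLi, C9=C10) | [Li+].[O-]C1=CC[C@@]2(C)C(=C1)CCC[C@@H]2C(=O)OCC[Si](C)(C)C | intermediate
13 | (4S,5R,7R)-7α-allyl enone ester | C=CC[C@@H]1C[C@@]2(C)C(=CC1=O)CCC[C@@H]2C(=O)OCC[Si](C)(C)C | intermediate
14 | (4S,5R,7R)-tert-butyldimethylsilyl dienol ether (C8=C9, C10=C1) | C=CC[C@@H]1C[C@@]2(C)C(C=C1O[Si](C)(C)C(C)(C)C)=CCC[C@@H]2C(=O)OCC[Si](C)(C)C | intermediate
15 | (1R,4S,5R,7R)-1β-hydroxy enone ester | C=CC[C@@H]1C[C@@]2(C)C(=CC1=O)[C@H](O)CC[C@@H]2C(=O)OCC[Si](C)(C)C | intermediate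
16 | (S)-4-benzyloxazolidin-2-one | O=C1N[C@@H](Cc2ccccc2)CO1 | starting material
17 | hexanoyl chloride | CCCCCC(Cl)=O | starting material
18 | lithium salt of (S)-4-benzyloxazolidin-2-one | [Li+].O=C1[N-][C@@H](Cc2ccccc2)CO1 | intermediate
19 | (S)-4-benzyl-3-hexanoyloxazolidin-2-one | CCCCCC(=O)N1[C@@H](Cc2ccccc2)COC1=O | intermediate
20 | sodium (Z)-enolate of 19 | [Na+].[O-]/C(=C\CCCC)N1[C@@H](Cc2ccccc2)COC1=O | intermediate
21 | (S)-4-benzyl-3-[(S)-2-methylhexanoyl]oxazolidin-2-one | O=C([C@@H](C)CCCC)N1[C@@H](Cc2ccccc2)COC1=O | intermediate
22 | (S)-2-methylhexan-1-ol | OC[C@@H](C)CCCC | intermediate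
23 | ethyl 2-(triphenyl-λ5-phosphanylidene)propanoate | CCOC(=O)C(C)=P(c1ccccc1)(c1ccccc1)c1ccccc1 | starting material
24 | (S)-2-methylhexanal | O=C[C@@H](C)CCCC | intermediate
25 | ethyl (S,E)-2,4-dimethyloct-2-enoate | CCOC(=O)/C(C)=C/[C@@H](C)CCCC | intermediate
26 | (S,E)-2,4-dimethyloct-2-enoic acid | OC(=O)/C(C)=C/[C@@H](C)CCCC | intermediate
27 | mixed anhydride of 26 with 2,4,6-trichlorobenzoic acid | O=C(OC(=O)/C(C)=C/[C@@H](C)CCCC)c1c(Cl)cc(Cl)cc1Cl | intermediate
28 | (1R,4S,5R,7R)-7-allyl 1-[(S,E)-2,4-dimethyloct-2-enoyloxy] enone 2-(trimethylsilyl)ethyl ester | C=CC[C@@H]1C[C@@]2(C)C(=CC1=O)[C@H](OC(=O)/C(C)=C/[C@@H](C)CCCC)CC[C@@H]2C(=O)OCC[Si](C)(C)C | intermediate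
29 | (1R,4S,5R,7R)-7-allyl 1-acyloxy enone 4-carboxylic acid | C=CC[C@@H]1C[C@@]2(C)C(=CC1=O)[C@H](OC(=O)/C(C)=C/[C@@H](C)CCCC)CC[C@@H]2C(=O)O | intermediate
30 | (1R,4S,5R,7S)-7-(2-oxoethyl) 1-acyloxy enone 4-carboxylic acid | O=CC[C@@H]1C[C@@]2(C)C(=CC1=O)[C@H](OC(=O)/C(C)=C/[C@@H](C)CCCC)CC[C@@H]2C(=O)O | intermediate
31 | integric acid | C=C(C=O)[C@@H]1C[C@@]2(C)C(=CC1=O)[C@H](OC(=O)/C(C)=C/[C@@H](C)CCCC)CC[C@@H]2C(=O)O | target

Total step count: 18. Longest linear sequence: 13 steps (steps 1 to 9 and 15 to 18); the side-chain acid takes 5 steps (steps 10 to 14).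

Steps most likely to fail

Step 9. The risk is poor facial selectivity of oxygen transfer to C1 of the dienol ether: ring A is more flexible than a steroid ring B, so attack anti to the C5 methyl group may compete or dominate. The fallback sets out from 14. The same oxidation then delivers the 1α-hydroxy enone F1, and its configuration is corrected while the ester is made: Mitsunobu esterification of F1 with acid 26 (PPh3, diisopropyl azodicarboxylate, toluene, 0 °C to rt) displaces the activated hydroxyl with inversion. The route is rejoined at 28, and step 15 is not needed.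

Step 5. The risk is unselective or β-face protonation of the ester enol that follows alcohol addition to the ketene, which would give the C4 epimer. The fallback sets out from 7. Photolysis as before then gives the C4-epimeric ester F2, alone or mixed with 9. The stereocentre is reset through the ester enolate: LiN(i-Pr)2 in THF at −78 °C gives the lithium ester enolate F3, the only carbanion the dithiolane-protected compound can form. F3 is protonated kinetically with a bulky acid (2,6-di-tert-butyl-4-methylphenol), which should be forced to the α face more strictly than the small alcohol. The route is rejoined at 9.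

Step 2. The risk is weak discrimination of the two enantiotopic carbonyl groups of the seven-membered dione in the amino-acid-mediated aldol step, so that the enedione forms with low enantiomeric purity. The fallback sets out from 3. Cyclisation without asymmetric induction (pyrrolidine, AcOH, toluene, reflux) gives the racemic enedione F4. Its enantiomers are separated by preparative chromatography on a chiral stationary phase (supercritical CO2/MeOH), and the (S)-enantiomer rejoins the route at 4.

Further compounds

F1 | step 9 | (1S,4S,5R,7R)-1α-hydroxy enone ester (C1 epimer of 15) | C=CC[C@@H]1C[C@@]2(C)C(=CC1=O)[C@@H](O)CC[C@@H]2C(=O)OCC[Si](C)(C)C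
F2 | step 5 | (4R,5R)-ester, C4 epimer of 9 (CO2R trans to the C5 methyl) | S1CCSC12CC[C@@]3(C)C(=C2)CCC[C@H]3C(=O)OCC[Si](C)(C)C
F3 | step 5 | lithium ester enolate derived from F2 | S1CCSC12CC[C@@]3(C)C(=C2)CCCC3=C([O-])OCC[Si](C)(C)C.[Li+]
F4 | step 2 | racemic 4a-methyl-4,4a,6,7,8,9-hexahydro-3H-benzo[7]annulene-2,5-dione | CC12CCC(=O)C=C1CCCCC2=O
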